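## The problem

The target is a chain of eight benzene rings, lettered A to H from the 2,4,6-trihydroxyphenyl end to the 3,4,5-trihydroxyphenyl end, held together only by seven diaryl ether oxygens and carrying twenty-one free hydroxyls. It has no stereocenter, so nothing has to control anything else in space; the task is regiochemistry on eight tetra- or penta-oxygenated rings and the making of aryl–oxygen bonds. These bonds differ sharply in crowding. The ring F carbon toward E and the ring B carbon toward A have C–H on both sides, but the ring C carbon toward D, the ring E carbon toward D and the ring G carbon toward H each lie between two oxygenated carbons. The ring D carbon toward E lies between two hydroxylated carbons, so the D–O–E ether carries four ortho oxygens, and copper-mediated couplings tolerate one hindered partner but not two. The free polyphenol, with its pyrogallol and hydroxyquinol arrays, is oxidised by air, base and metals, so every hydroxyl must travel as an ether and be freed in the last operation; before that, the ring A trimethyl ether is a phloroglucinol-type π-nucleophile that will not survive Vilsmeier reagents, halogens or hot acid. In ring D the carbon bound to the oxygen leading to ring C (D-C1) has C–H on both sides (D-C2 and D-C6), and beyond these sit the three contiguous oxygenated carbons D-C3, D-C4 and D-C5. The unit C2–C1–C6 therefore matches a symmetric 2-aryloxymalonaldehyde whose aryloxy group is the whole A–B–C unit, and C3–C4–C5 matches the chain of a 4-methoxyacetoacetate, so ring D can be built on the hindered ring C oxygen instead of being coupled to it.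

## Retrosynthesis

**41 ⇒ 40 (protecting groups).** All hydroxyls are carried as methyl ethers and the last step cleaves the twenty O–CH3 bonds of 40 with BBr3, which leaves diaryl ethers intact. Methyl is preferred to benzyl because every building block is commercial as its methyl ether and because methyl ethers are inert to TiCl4 at low temperature, peracid, LiAlH4 and copper catalysis. The price is one harsh final step on a large molecule.

**40 ⇒ 38 ⇒ 37 (last ring D oxygen).** The hydroxyl of 40 on ring D next to the D–O–E ether is traced to a formyl group (Dakin oxidation of 38), and that to the hydroxymethyl group of 37. This is the one ring D heteroatom that the cyclocondensation cannot deliver directly: it arrives as the ester carbon of the salicylate. The Dakin step needs only one ortho oxygen to favour aryl migration, and the ortho aryloxy group supplies it.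

**37 ⇒ 27 + 36 (E–O–F bond).** The cut is made at the ring F carbon that has C–H on both sides. It is preferred to the neighbouring F–O–G cut because it divides the octamer into a pentamer (27) and a trimer (36) and puts the unhindered partner on the halide side. The forward reaction is an Ullmann coupling of an ortho-aryloxy phenol with an unhindered aryl bromide.

**36 ⇒ 32 + 35; 32 ⇒ 30 ⇒ 28 + 29; 35 ⇒ 34 ⇒ 33 (rings F to H).** The F–O–G bond is cut at the ring F carbon; the dihalide 35 offers an iodide at that carbon and a bromide at the carbon reserved for ring E. The hindered H–O–G bond is cut at the ring G carbon ortho to a formyl group (29), which is then turned into the ring G hydroxyl of 32 by Dakin oxidation. Both partners are commercial, and the aldehyde serves first as an ortho activator for copper and then as a latent phenol.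

**27 ⇒ 26 ⇒ 25 ⇒ 23 ⇒ 20 + 22; 22 ⇒ 21 (D–O–E bond).** This is the tetra-ortho-substituted ether, and no copper coupling is trusted with it. Ring E is instead introduced as bromoquinone 22: every ring carbon of a quinone is β to a carbonyl, so the hindered phenoxide of 20 can add and expel bromide. After reduction the two hydroquinone oxygens differ: one lies between two methoxy groups, the other between the new aryloxy group and C–H. Pivaloylation of the less hindered one, methylation of the other, and one hydride step that both removes the pivalate and reduces the ring D ester give 27.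

**20 ⇒ 16 + 19 (key disconnection).** Ring D of salicylate 20 is cut at the two bonds that join its C–H carbons to C3 and C5. This removes an entire ring and replaces a doubly hindered C–O coupling at ring C with a condensation at carbon. The alternative of coupling a preformed ring D to the ring C phenol would be a tri-ortho-substituted Ullmann reaction followed by the tetra-ortho one. The forward reaction asks only that the silyl dienolate react with the aldehyde faster than the electron-rich rings do.

**16 ⇒ 15 ⇒ 13 ⇒ 11 ⇒ 10 (the dielectrophile).** Direct O-alkylation of 10 with bromomalonaldehyde is set aside: that reagent is a fully enolised vinylogous acid which a phenoxide merely deprotonates, leaving its C–Br carbon sp2 in a delocalised anion. Vilsmeier formylation of an aryloxyacetic acid or acetal is set aside because ring A would be formylated first. The oxygen–carbon bond is therefore made by allylation, the allyl group is cut to aldehyde 13, and the second formyl carbon comes from Bredereck's reagent, which is not electrophilic toward arenes.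

**19 ⇒ 18 ⇒ 17 (the dinucleophile).** Two successive silylations of commercial methyl 4-methoxyacetoacetate give the diene; the 4-methoxy group becomes the ring D methoxy group.

**10 ⇒ 8 ⇒ 5 + 7; 7 ⇒ 6; 5 ⇒ 3 ⇒ 1 + 2 (rings A to C).** The B–O–C bond is cut at the ring C carbon that has a C–H neighbour and an ortho formyl group (7); the hindered ring C hydroxyl then comes from that formyl group by Dakin oxidation, so it never has to act in a coupling. The A–O–B bond is cut at the unhindered ring B carbon para to a formyl group (2), which becomes the hindered ring B hydroxyl of 5 in the same way. Aldehyde 7 is one formylation from bromide 6, which has only one kind of free position.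

## Roads not taken

Alternative 1: Both aryl–oxygen bonds of ring F would be cut. In the forward sense the phenoxide of the A–E pentamer phenol A3 would displace the para fluorine of 2,4,6-trifluorobenzaldehyde A2, and the phenoxide of 32 would then displace an ortho fluorine to give octaaryl ether A1. Methoxide exchange of the last fluorine and a Dakin oxidation would complete ring F. The merits are real: the two halves are united in one flask without copper, at carbons activated by the formyl group, and the para-before-ortho order is the normal one. At the ring F junction this is at least as good as steps 20 to 23 of the chosen plan and probably shorter. Its weak points lie elsewhere. A3 already contains the hindered ethers at rings C, D and E, which the linchpin does nothing to make; aryloxy groups on an activated ring can be exchanged by a second phenoxide; and the last fluorine must be replaced by methoxide without displacing either aryloxy group. The chosen plan sets against the better ring F junction a solution to the hardest bond at ring D, which this alternative leaves open.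

Alternative 2: Two carbon–carbon bonds of ring C would be cut. Heating aryloxyacetylene A5 with aryloxycyclobutenone A6 would open the cyclobutenone to a vinylketene, add the alkyne, reopen and close by 6π electrocyclisation to phenol A4, with both flanking ethers of ring C in place. It builds a ring and two bonds, as the chosen step does, and avoids copper at ring C. It also delivers ring D with all three oxygens present, so the three steps the chosen plan spends turning an ester into a hydroxyl (steps 17, 24 and 25 in part) would not be needed; in that respect it is better. Against this, A5 and A6 are both sensitive compounds that each need several steps (an aryl ynol ether of a hindered phenol; a 4-unsubstituted alkoxycyclobutenone from a squarate by exchange and selective reduction), and the cascade needs heat on both. After debenzylation the ring D phenol between two methoxy groups still has to be joined to ring E, so the tetra-ortho bond remains. The chosen plan sets against the saved steps precursors made from a phenol and a commercial keto ester by routine operations, a low-temperature key step, and a ring D ester that lets one hydride step unmask the ring E hydroxyl.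

Alternative 3: The ring G bond between the future ring F ether carbon and the lone C–H carbon would be cut. Thermolysis of 4-(1-methoxyvinyl)cyclobutenone A8 would give a dienylketene whose 6π closure and tautomerisation give phenol A7. The regiochemistry of the pentaoxygenated ring is fixed by the squarate and no metal is needed, which is cleaner than a copper coupling. But A7 is the same compound as 32, which steps 18 and 19 make from two commercial materials. The squarate route needs aryloxy exchange, a regioselective addition of a 1-methoxyvinyl metal, O-methylation and thermolysis to reach it. It also spends the ring-forming event on the least hindered end of the molecule and leaves the ring D ethers to couplings. It would be a credible reserve if step 18 failed; as the central idea it gives less than building ring D.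

Key step: step 12

Remarks on the chemistry and on notation:
- Silyl enol ethers 16, 18 and 19 and enaminoaldehyde 14 are written as single geometric isomers; any E/Z mixture converges on the same arene. Dialdehyde 15 is expected to exist as its enol.
- "ABC-oxy" stands for 6-[2,6-dimethoxy-4-(2,4,6-trimethoxyphenoxy)phenoxy]-2,3,4-trimethoxyphenoxy (protected rings A–B–C bound through the hindered ring C oxygen).
- "FGH-oxy" stands for 3,4-dimethoxy-5-[3,4,5-trimethoxy-2-(3,4,5-trimethoxyphenoxy)phenoxy]phenoxy.
- Compounds 1, 2, 6, 17, 21, 28, 29 and 33 are taken as commercial.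

Step 1
Reactants: 1 2,4,6-trimethoxyphenol; 2 4-bromo-2,6-dimethoxybenzaldehyde
Product: 3 2,6-dimethoxy-4-(2,4,6-trimethoxyphenoxy)benzaldehyde
Conditions: CuI (10 mol%), picolinic acid (20 mol%), K3PO4, DMSO, 90 °C, Ar
Reagents that add atoms: none
Why: Ullmann diaryl ether coupling; the picolinic acid system accepts di-ortho-substituted phenols, and the bromide is unhindered and activated by the para formyl group.

Step 2
Reactants: 3 2,6-dimethoxy-4-(2,4,6-trimethoxyphenoxy)benzaldehyde
Product: 5 2,6-dimethoxy-4-(2,4,6-trimethoxyphenoxy)phenol, via aryl formate 4 (not isolated)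
Conditions: mCPBA, CH2Cl2, 0 °C to rt; then K2CO3, MeOH, rt
Reagents that add atoms: 3-chloroperoxybenzoic acid, OOC(=O)c1cccc(Cl)c1
Why: Dakin-type Baeyer–Villiger oxidation; two ortho methoxy groups and a para aryloxy group make aryl migration fast, and methanolysis of the formate frees the ring B phenol.

Step 3
Reactants: 6 5-bromo-1,2,3-trimethoxybenzene
Product: 7 6-bromo-2,3,4-trimethoxybenzaldehyde
Conditions: Cl2CHOCH3, TiCl4, CH2Cl2, 0 °C; then H2O
Reagents that add atoms: dichloromethyl methyl ether, COC(Cl)Cl; water, O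
Why: Rieche formylation; the two free positions of 6 are equivalent and each is ortho and para to methoxy groups, so only one aldehyde can form.

Step 4
Reactants: 5 2,6-dimethoxy-4-(2,4,6-trimethoxyphenoxy)phenol; 7 6-bromo-2,3,4-trimethoxybenzaldehyde
Product: 8 6-[2,6-dimethoxy-4-(2,4,6-trimethoxyphenoxy)phenoxy]-2,3,4-trimethoxybenzaldehyde
Conditions: CuI (20 mol%), picolinic acid (40 mol%), K3PO4, DMSO, 100 °C, Ar
Reagents that add atoms: none
Why: Ullmann coupling of a hindered phenol with an aryl bromide that has only one ortho substituent, a formyl group that assists copper insertion; the product is a tri-ortho-substituted ether, within the reach of this catalyst.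

Step 5
Reactants: 8 6-[2,6-dimethoxy-4-(2,4,6-trimethoxyphenoxy)phenoxy]-2,3,4-trimethoxybenzaldehyde
Product: 10 6-[2,6-dimethoxy-4-(2,4,6-trimethoxyphenoxy)phenoxy]-2,3,4-trimethoxyphenol, via aryl formate 9 (not isolated)
Conditions: mCPBA, NaHCO3, CH2Cl2, 0 °C; then K2CO3, MeOH, rt
Reagents that add atoms: 3-chloroperoxybenzoic acid, OOC(=O)c1cccc(Cl)c1
Why: Dakin-type Baeyer–Villiger oxidation of an aldehyde flanked by methoxy and aryloxy groups with a para methoxy group; it creates the hindered ring C hydroxyl without a coupling at that carbon.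

Step 6
Reactants: 10 6-[2,6-dimethoxy-4-(2,4,6-trimethoxyphenoxy)phenoxy]-2,3,4-trimethoxyphenol
Product: 11 3-(ABC-oxy)prop-1-ene (allyl ether of 10)
Conditions: allyl bromide, K2CO3, DMF, 50 °C
Reagents that add atoms: allyl bromide, C=CCBr
Why: Williamson ether synthesis; allyl bromide is reactive enough to alkylate a phenoxide with two ortho oxygen substituents.

Step 7
Reactants: 11 3-(ABC-oxy)prop-1-ene
Product: 13 2-(ABC-oxy)acetaldehyde, via racemic 1,2-diol 12 (not isolated)
Conditions: OsO4 (2 mol%), NaIO4, 2,6-lutidine, dioxane/H2O, rt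
Reagents that add atoms: osmium tetroxide, O=[Os](=O)(=O)=O; sodium periodate, [Na+].[O-]I(=O)(=O)=O
Why: Lemieux–Johnson oxidative cleavage; it is chosen over ozonolysis because ozone would attack the polymethoxyarenes, and the stereocenter of the transient diol is destroyed in the cleavage.

Step 8
Reactants: 13 2-(ABC-oxy)acetaldehyde
Product: 15 2-(ABC-oxy)malonaldehyde, via enaminoaldehyde 14 (not isolated)
Conditions: t-BuOCH(NMe2)2, toluene, 70 °C; then NaOH, EtOH/H2O, 70 °C; then HCl to pH 3
Reagents that add atoms: tert-butoxybis(dimethylamino)methane, CN(C)C(OC(C)(C)C)N(C)C; water (as aqueous NaOH), O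
Why: Aminomethylenation of the α-methylene of an aldehyde with Bredereck's reagent, then alkaline hydrolysis of the vinylogous formamide; the formamidinium species does not attack ring A, unlike a Vilsmeier reagent.

Step 9
Reactants: 15 2-(ABC-oxy)malonaldehyde
Product: 16 (E)-2-(ABC-oxy)-3-(trimethylsilyloxy)prop-2-enal
Conditions: Me3SiCl, Et3N, CH2Cl2, rt; filtration and evaporation, used crude
Reagents that add atoms: chlorotrimethylsilane, C[Si](C)(C)Cl
Why: O-silylation of the enol of a 1,3-dicarbonyl compound; it gives the 3-silyloxy-2-enal form in which such dielectrophiles are used in Lewis acid cyclocondensations.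

Step 10
Reactants: 17 methyl 4-methoxyacetoacetate
Product: 18 methyl (Z)-4-methoxy-3-(trimethylsilyloxy)but-2-enoate
Conditions: Me3SiCl, Et3N, toluene, rt
Reagents that add atoms: chlorotrimethylsilane, C[Si](C)(C)Cl
Why: O-silylation of the β-keto ester enol, the standard first stage of a 1,3-bis(silyloxy)diene synthesis.

Step 11
Reactants: 18 methyl (Z)-4-methoxy-3-(trimethylsilyloxy)but-2-enoate
Product: 19 (1Z,3Z)-1,4-dimethoxy-1,3-bis(trimethylsilyloxy)buta-1,3-diene
Conditions: LiN(iPr)2, THF, −78 °C; then Me3SiCl, −78 °C to rt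
Reagents that add atoms: chlorotrimethylsilane, C[Si](C)(C)Cl
Why: Deprotonation to the ester enolate and O-silylation give the silyl ketene acetal, a masked dianion of the keto ester with both termini nucleophilic.

Step 12
Reactants: 16 (E)-2-(ABC-oxy)-3-(trimethylsilyloxy)prop-2-enal; 19 (1Z,3Z)-1,4-dimethoxy-1,3-bis(trimethylsilyloxy)buta-1,3-diene
Product: 20 methyl 2-hydroxy-3-methoxy-5-(ABC-oxy)benzoate
Conditions: TiCl4 (2 equiv), CH2Cl2, −78 °C to 20 °C, 19 in excess; then aqueous HCl
Reagents that add atoms: none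
Why: TiCl4 binds the formyl group of 16, and the terminal methoxy-bearing carbon of 19, its most nucleophilic site, adds in a Mukaiyama aldol step to form the bond between the methoxy carbon and one C–H carbon of ring D. The silyl enol ether end of the former malonaldehyde is thereby released as a second Lewis acid-bound aldehyde, and the central carbon of the β-keto ester enolate closes onto it in a 6-exo-trig aldol step, forming the bond between the ester-bearing carbon and the other C–H carbon. Loss of two equivalents of silanol or water and enolisation then aromatise ring D, the former 3-silyloxy oxygen becoming the phenol hydrogen-bonded to the ester. The closest known reaction type is the Lewis acid-mediated formal (3+3) cyclocondensation of 1,3-bis(silyloxy)-1,3-butadienes with 3-silyloxy-2-en-1-ones, which has been used with 2-aryloxy dielectrophiles to make diaryl ethers and with 4-methoxy dienes to make 3-methoxysalicylates. No stereocenter is formed. No regiocontrol is needed because the two electrophilic carbons of 16 are equivalent, and the order of bond formation follows from the higher nucleophilicity of the diene terminus. The selectivity that is needed is chemoselectivity for the aldehyde over ring A; it rests on the far higher nucleophilicity of a silyl dienolate compared with a trimethoxyarene, on low temperature and on an excess of 19.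

Step 13
Reactants: 21 2,6-dimethoxy-1,4-benzoquinone
Product: 22 3-bromo-2,6-dimethoxy-1,4-benzoquinone
Conditions: Br2 (1 equiv), AcOH/CHCl3, rt
Reagents that add atoms: bromine, BrBr
Why: Bromination at the α-carbon of the vinylogous ester by addition of Br2 and loss of HBr; one equivalent limits dibromination.

Step 14
Reactants: 20 methyl 2-hydroxy-3-methoxy-5-(ABC-oxy)benzoate; 22 3-bromo-2,6-dimethoxy-1,4-benzoquinone
Product: 23 methyl 2-[(2,4-dimethoxy-3,6-dioxocyclohexa-1,4-dien-1-yl)oxy]-3-methoxy-5-(ABC-oxy)benzoate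
Conditions: Cs2CO3, MeCN, 0 °C to rt, Ar, dark
Reagents that add atoms: none
Why: Addition–elimination of a phenoxide on a haloquinone; the bromine-bearing carbon is β to the more electrophilic carbonyl and bromide leaves irreversibly, so the tetra-ortho-substituted ether forms without a metal.

Step 15
Reactants: 23 methyl 2-[(2,4-dimethoxy-3,6-dioxocyclohexa-1,4-dien-1-yl)oxy]-3-methoxy-5-(ABC-oxy)benzoate
Product: 25 methyl 2-[3-hydroxy-2,4-dimethoxy-6-(pivaloyloxy)phenoxy]-3-methoxy-5-(ABC-oxy)benzoate, via hydroquinone 24 (not isolated)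
Conditions: H2 (1 atm), Pd/C, EtOAc, rt; filtration under Ar; then t-BuCOCl (1.05 equiv), pyridine, DMAP (5 mol%), −20 to 0 °C
Reagents that add atoms: pivaloyl chloride, CC(C)(C)C(Cl)=O
Why: Quinone hydrogenation followed by sterically controlled monoacylation; the hydroxyl between two methoxy groups is shielded on both sides, while the one next to C–H has a single ortho substituent and should take the bulky acyl group.

Step 16
Reactants: 25 methyl 2-[3-hydroxy-2,4-dimethoxy-6-(pivaloyloxy)phenoxy]-3-methoxy-5-(ABC-oxy)benzoate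
Product: 26 methyl 3-methoxy-2-[2,3,4-trimethoxy-6-(pivaloyloxy)phenoxy]-5-(ABC-oxy)benzoate
Conditions: CH3I, K2CO3, acetone, 50 °C
Reagents that add atoms: iodomethane, CI
Why: Williamson methylation of the remaining syringol-type hydroxyl; the pivalate cannot migrate to a para oxygen and is stable to anhydrous carbonate.

Step 17
Reactants: 26 methyl 3-methoxy-2-[2,3,4-trimethoxy-6-(pivaloyloxy)phenoxy]-5-(ABC-oxy)benzoate
Product: 27 [2-(6-hydroxy-2,3,4-trimethoxyphenoxy)-3-methoxy-5-(ABC-oxy)phenyl]methanol
Conditions: LiAlH4, THF, 0 °C to rt; aqueous potassium sodium tartrate work-up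
Reagents that add atoms: none
Why: Hydride reduction of both esters in one operation: the methyl ester becomes the benzylic alcohol and the aryl pivalate is cleaved to the ring E phenol.

Step 18
Reactants: 28 3,4,5-trimethoxyphenol; 29 2-bromo-3,4,5-trimethoxybenzaldehyde
Product: 30 3,4,5-trimethoxy-2-(3,4,5-trimethoxyphenoxy)benzaldehyde
Conditions: CuI (10 mol%), picolinic acid (20 mol%), K3PO4, DMSO, 90 °C, Ar
Reagents that add atoms: none
Why: Ullmann coupling of an unhindered phenol with a bromide activated by an ortho formyl group; only the halide partner is hindered.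

Step 19
Reactants: 30 3,4,5-trimethoxy-2-(3,4,5-trimethoxyphenoxy)benzaldehyde
Product: 32 3,4,5-trimethoxy-2-(3,4,5-trimethoxyphenoxy)phenol, via aryl formate 31 (not isolated)
Conditions: mCPBA, CH2Cl2, 0 °C to rt; then K2CO3, MeOH, rt
Reagents that add atoms: 3-chloroperoxybenzoic acid, OOC(=O)c1cccc(Cl)c1
Why: Dakin-type Baeyer–Villiger oxidation, favoured by the ortho aryloxy and para methoxy groups; it gives the ring G hydroxyl next to C–H.

Step 20
Reactants: 33 4-bromo-2-methoxyphenol
Product: 34 4-bromo-2-iodo-6-methoxyphenol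
Conditions: N-iodosuccinimide, TsOH (10 mol%), MeCN, rt
Reagents that add atoms: N-iodosuccinimide, O=C1CCC(=O)N1I
Why: Electrophilic iodination directed by the hydroxyl to its only free ortho position, the para position being blocked by bromine.

Step 21
Reactants: 34 4-bromo-2-iodo-6-methoxyphenol
Product: 35 5-bromo-1-iodo-2,3-dimethoxybenzene
Conditions: CH3I, K2CO3, acetone, 50 °C
Reagents that add atoms: iodomethane, CI
Why: Williamson methylation of the phenol.

Step 22
Reactants: 32 3,4,5-trimethoxy-2-(3,4,5-trimethoxyphenoxy)phenol; 35 5-bromo-1-iodo-2,3-dimethoxybenzene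
Product: 36 5-bromo-1,2-dimethoxy-3-[3,4,5-trimethoxy-2-(3,4,5-trimethoxyphenoxy)phenoxy]benzene
Conditions: CuI (10 mol%), picolinic acid (20 mol%), K3PO4, DMSO, 80 °C, Ar; 35 in excess
Reagents that add atoms: none
Why: Halogen-selective Ullmann coupling; monovalent copper inserts into the C–I bond well before the C–Br bond, and an excess of 35 suppresses a second coupling at bromine.

Step 23
Reactants: 27 [2-(6-hydroxy-2,3,4-trimethoxyphenoxy)-3-methoxy-5-(ABC-oxy)phenyl]methanol; 36 5-bromo-1,2-dimethoxy-3-[3,4,5-trimethoxy-2-(3,4,5-trimethoxyphenoxy)phenoxy]benzene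
Product: 37 {2-[6-(FGH-oxy)-2,3,4-trimethoxyphenoxy]-3-methoxy-5-(ABC-oxy)phenyl}methanol
Conditions: CuI (30 mol%), picolinic acid (60 mol%), K3PO4, DMSO, 100 °C, Ar
Reagents that add atoms: none
Why: Ullmann coupling at an aryl bromide with C–H on both sides; the phenol has one ortho substituent, and the benzylic alcohol is not deprotonated by phosphate and should not compete.

Step 24
Reactants: 37 {2-[6-(FGH-oxy)-2,3,4-trimethoxyphenoxy]-3-methoxy-5-(ABC-oxy)phenyl}methanol
Product: 38 2-[6-(FGH-oxy)-2,3,4-trimethoxyphenoxy]-3-methoxy-5-(ABC-oxy)benzaldehyde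
Conditions: MnO2 (activated, excess), CH2Cl2, rt
Reagents that add atoms: none
Why: Selective oxidation of a benzylic alcohol to the aldehyde; no free phenol is left that the oxidant could attack.

Step 25
Reactants: 38 2-[6-(FGH-oxy)-2,3,4-trimethoxyphenoxy]-3-methoxy-5-(ABC-oxy)benzaldehyde
Product: 40 2-[6-(FGH-oxy)-2,3,4-trimethoxyphenoxy]-3-methoxy-5-(ABC-oxy)phenol, via aryl formate 39 (not isolated)
Conditions: mCPBA, NaHCO3, CH2Cl2, 0 °C; then K2CO3, MeOH, rt, Ar
Reagents that add atoms: 3-chloroperoxybenzoic acid, OOC(=O)c1cccc(Cl)c1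
Why: Dakin-type Baeyer–Villiger oxidation of a 2-aryloxybenzaldehyde, a substrate class on which aryl migration is established; it installs the last ring D oxygen.

Step 26
Reactants: 40 2-[6-(FGH-oxy)-2,3,4-trimethoxyphenoxy]-3-methoxy-5-(ABC-oxy)phenol
Product: 41 CNP0309601.0 (octaaryl heptaether with twenty-one free hydroxyls)
Conditions: BBr3 (excess), CH2Cl2, −78 °C to rt, Ar; then MeOH/H2O, 0 °C; reversed-phase chromatography under Ar
Reagents that add atoms: none
Why: Lewis acid cleavage of all twenty aryl methyl ethers by bromide attack on the O-methyl carbon of the boron complexes; diaryl ether bonds are not cleaved because neither carbon is open to substitution.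

## Compound list

1 | 2,4,6-trimethoxyphenol | COc1cc(OC)c(O)c(OC)c1 | starting material
2 | 4-bromo-2,6-dimethoxybenzaldehyde | COc1cc(Br)cc(OC)c1C=O | starting material
3 | 2,6-dimethoxy-4-(2,4,6-trimethoxyphenoxy)benzaldehyde | COc1cc(OC)c(Oc2cc(OC)c(C=O)c(OC)c2)c(OC)c1 | intermediate
4 | 2,6-dimethoxy-4-(2,4,6-trimethoxyphenoxy)phenyl formate | COc1cc(OC)c(Oc2cc(OC)c(OC=O)c(OC)c2)c(OC)c1 | intermediate
5 | 2,6-dimethoxy-4-(2,4,6-trimethoxyphenoxy)phenol | COc1cc(OC)c(Oc2cc(OC)c(O)c(OC)c2)c(OC)c1 | intermediate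
6 | 5-bromo-1,2,3-trimethoxybenzene | COc1cc(Br)cc(OC)c1OC | starting material
7 | 6-bromo-2,3,4-trimethoxybenzaldehyde | COc1cc(Br)c(C=O)c(OC)c1OC | intermediate
8 | 6-[2,6-dimethoxy-4-(2,4,6-trimethoxyphenoxy)phenoxy]-2,3,4-trimethoxybenzaldehyde | COc1cc(OC)c(Oc2cc(OC)c(Oc3cc(OC)c(OC)c(OC)c3C=O)c(OC)c2)c(OC)c1 | intermediate
9 | 6-[2,6-dimethoxy-4-(2,4,6-trimethoxyphenoxy)phenoxy]-2,3,4-trimethoxyphenyl formate | COc1cc(OC)c(Oc2cc(OC)c(Oc3cc(OC)c(OC)c(OC)c3OC=O)c(OC)c2)c(OC)c1 | intermediate
10 | 6-[2,6-dimethoxy-4-(2,4,6-trimethoxyphenoxy)phenoxy]-2,3,4-trimethoxyphenol | COc1cc(OC)c(Oc2cc(OC)c(Oc3cc(OC)c(OC)c(OC)c3O)c(OC)c2)c(OC)c1 | intermediate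
11 | 3-(ABC-oxy)prop-1-ene | COc1cc(OC)c(Oc2cc(OC)c(Oc3cc(OC)c(OC)c(OC)c3OCC=C)c(OC)c2)c(OC)c1 | intermediate
12 | 3-(ABC-oxy)propane-1,2-diol (racemic) | COc1cc(OC)c(Oc2cc(OC)c(Oc3cc(OC)c(OC)c(OC)c3OCC(O)CO)c(OC)c2)c(OC)c1 | intermediate
13 | 2-(ABC-oxy)acetaldehyde | COc1cc(OC)c(Oc2cc(OC)c(Oc3cc(OC)c(OC)c(OC)c3OCC=O)c(OC)c2)c(OC)c1 | intermediate
14 | (Z)-3-(dimethylamino)-2-(ABC-oxy)prop-2-enal | COc1cc(OC)c(Oc2cc(OC)c(Oc3cc(OC)c(OC)c(OC)c3OC(/C=O)=C\N(C)C)c(OC)c2)c(OC)c1 | intermediate
15 | 2-(ABC-oxy)malonaldehyde | COc1cc(OC)c(Oc2cc(OC)c(Oc3cc(OC)c(OC)c(OC)c3OC(C=O)C=O)c(OC)c2)c(OC)c1 | intermediate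
16 | (E)-2-(ABC-oxy)-3-(trimethylsilyloxy)prop-2-enal | COc1cc(OC)c(Oc2cc(OC)c(Oc3cc(OC)c(OC)c(OC)c3OC(/C=O)=C/O[Si](C)(C)C)c(OC)c2)c(OC)c1 | intermediate
17 | methyl 4-methoxyacetoacetate | COCC(=O)CC(=O)OC | starting material
18 | methyl (Z)-4-methoxy-3-(trimethylsilyloxy)but-2-enoate | COC/C(O[Si](C)(C)C)=C/C(=O)OC | intermediate
19 | (1Z,3Z)-1,4-dimethoxy-1,3-bis(trimethylsilyloxy)buta-1,3-diene | CO/C=C(\O[Si](C)(C)C)/C=C(/OC)O[Si](C)(C)C | intermediate
20 | methyl 2-hydroxy-3-methoxy-5-(ABC-oxy)benzoate | COc1cc(OC)c(Oc2cc(OC)c(Oc3cc(OC)c(OC)c(OC)c3Oc4cc(OC)c(O)c(C(=O)OC)c4)c(OC)c2)c(OC)c1 | intermediate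
21 | 2,6-dimethoxy-1,4-benzoquinone | COC1=CC(=O)C=C(OC)C1=O | starting material
22 | 3-bromo-2,6-dimethoxy-1,4-benzoquinone | COC1=CC(=O)C(Br)=C(OC)C1=O | intermediate
23 | methyl 2-[(2,4-dimethoxy-3,6-dioxocyclohexa-1,4-dien-1-yl)oxy]-3-methoxy-5-(ABC-oxy)benzoate | COc1cc(OC)c(Oc2cc(OC)c(Oc3cc(OC)c(OC)c(OC)c3Oc4cc(OC)c(OC5=C(OC)C(=O)C(OC)=CC5=O)c(C(=O)OC)c4)c(OC)c2)c(OC)c1 | intermediate
24 | methyl 2-(3,6-dihydroxy-2,4-dimethoxyphenoxy)-3-methoxy-5-(ABC-oxy)benzoate | COc1cc(OC)c(Oc2cc(OC)c(Oc3cc(OC)c(OC)c(OC)c3Oc4cc(OC)c(Oc5c(O)cc(OC)c(O)c5OC)c(C(=O)OC)c4)c(OC)c2)c(OC)c1 | intermediate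
25 | methyl 2-[3-hydroxy-2,4-dimethoxy-6-(pivaloyloxy)phenoxy]-3-methoxy-5-(ABC-oxy)benzoate | COc1cc(OC)c(Oc2cc(OC)c(Oc3cc(OC)c(OC)c(OC)c3Oc4cc(OC)c(Oc5c(OC(=O)C(C)(C)C)cc(OC)c(O)c5OC)c(C(=O)OC)c4)c(OC)c2)c(OC)c1 | intermediate
26 | methyl 3-methoxy-2-[2,3,4-trimethoxy-6-(pivaloyloxy)phenoxy]-5-(ABC-oxy)benzoate | COc1cc(OC)c(Oc2cc(OC)c(Oc3cc(OC)c(OC)c(OC)c3Oc4cc(OC)c(Oc5c(OC(=O)C(C)(C)C)cc(OC)c(OC)c5OC)c(C(=O)OC)c4)c(OC)c2)c(OC)c1 | intermediate
27 | [2-(6-hydroxy-2,3,4-trimethoxyphenoxy)-3-methoxy-5-(ABC-oxy)phenyl]methanol | COc1cc(OC)c(Oc2cc(OC)c(Oc3cc(OC)c(OC)c(OC)c3Oc4cc(OC)c(Oc5c(O)cc(OC)c(OC)c5OC)c(CO)c4)c(OC)c2)c(OC)c1 | intermediate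
28 | 3,4,5-trimethoxyphenol | COc1cc(O)cc(OC)c1OC | starting material
29 | 2-bromo-3,4,5-trimethoxybenzaldehyde | COc1cc(C=O)c(Br)c(OC)c1OC | starting material
30 | 3,4,5-trimethoxy-2-(3,4,5-trimethoxyphenoxy)benzaldehyde | COc1cc(Oc2c(C=O)cc(OC)c(OC)c2OC)cc(OC)c1OC | intermediate
31 | 3,4,5-trimethoxy-2-(3,4,5-trimethoxyphenoxy)phenyl formate | COc1cc(Oc2c(OC=O)cc(OC)c(OC)c2OC)cc(OC)c1OC | intermediate
32 | 3,4,5-trimethoxy-2-(3,4,5-trimethoxyphenoxy)phenol | COc1cc(Oc2c(O)cc(OC)c(OC)c2OC)cc(OC)c1OC | intermediate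
33 | 4-bromo-2-methoxyphenol | COc1cc(Br)ccc1O | starting material
34 | 4-bromo-2-iodo-6-methoxyphenol | COc1cc(Br)cc(I)c1O | intermediate
35 | 5-bromo-1-iodo-2,3-dimethoxybenzene | COc1cc(Br)cc(I)c1OC | intermediate
36 | 5-bromo-1,2-dimethoxy-3-[3,4,5-trimethoxy-2-(3,4,5-trimethoxyphenoxy)phenoxy]benzene | COc1cc(Br)cc(Oc2cc(OC)c(OC)c(OC)c2Oc2cc(OC)c(OC)c(OC)c2)c1OC | intermediate
37 | {2-[6-(FGH-oxy)-2,3,4-trimethoxyphenoxy]-3-methoxy-5-(ABC-oxy)phenyl}methanol | COc1cc(OC)c(Oc2cc(OC)c(Oc3cc(OC)c(OC)c(OC)c3Oc4cc(OC)c(Oc5c(Oc6cc(OC)c(OC)c(Oc7cc(OC)c(OC)c(OC)c7Oc8cc(OC)c(OC)c(OC)c8)c6)cc(OC)c(OC)c5OC)c(CO)c4)c(OC)c2)c(OC)c1 | intermediate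
38 | 2-[6-(FGH-oxy)-2,3,4-trimethoxyphenoxy]-3-methoxy-5-(ABC-oxy)benzaldehyde | COc1cc(OC)c(Oc2cc(OC)c(Oc3cc(OC)c(OC)c(OC)c3Oc4cc(OC)c(Oc5c(Oc6cc(OC)c(OC)c(Oc7cc(OC)c(OC)c(OC)c7Oc8cc(OC)c(OC)c(OC)c8)c6)cc(OC)c(OC)c5OC)c(C=O)c4)c(OC)c2)c(OC)c1 | intermediate
39 | 2-[6-(FGH-oxy)-2,3,4-trimethoxyphenoxy]-3-methoxy-5-(ABC-oxy)phenyl formate | COc1cc(OC)c(Oc2cc(OC)c(Oc3cc(OC)c(OC)c(OC)c3Oc4cc(OC)c(Oc5c(Oc6cc(OC)c(OC)c(Oc7cc(OC)c(OC)c(OC)c7Oc8cc(OC)c(OC)c(OC)c8)c6)cc(OC)c(OC)c5OC)c(OC=O)c4)c(OC)c2)c(OC)c1 | intermediate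
40 | 2-[6-(FGH-oxy)-2,3,4-trimethoxyphenoxy]-3-methoxy-5-(ABC-oxy)phenol | COc1cc(OC)c(Oc2cc(OC)c(Oc3cc(OC)c(OC)c(OC)c3Oc4cc(OC)c(Oc5c(Oc6cc(OC)c(OC)c(Oc7cc(OC)c(OC)c(OC)c7Oc8cc(OC)c(OC)c(OC)c8)c6)cc(OC)c(OC)c5OC)c(O)c4)c(OC)c2)c(OC)c1 | intermediate
41 | CNP0309601.0, the fully demethylated form of 40 (rings A to H, seven ether oxygens, twenty-one hydroxyls) | Oc1cc(O)c(Oc2cc(O)c(Oc3cc(O)c(O)c(O)c3Oc3cc(O)c(Oc4c(Oc5cc(O)c(O)c(Oc6cc(O)c(O)c(O)c6Oc6cc(O)c(O)c(O)c6)c5)cc(O)c(O)c4O)c(O)c3)c(O)c2)c(O)c1 | target

## Step count and risks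

Total: 26 steps. Longest linear sequence: 17 steps (steps 1, 2, 4 to 9, 12, 14 to 17, 23 to 26).

Step 12 (key step). What may go wrong: Lewis acid-triggered Friedel–Crafts hydroxyalkylation of ring A by the titanium-bound formyl group, or desilylation of 16 or 19 by adventitious acid leading to open-chain aldol products that do not aromatise. Fallback: set out from enaminoaldehyde 14, isolated instead of hydrolysed. Condensation with dimethylammonium tetrafluoroborate in hot ethanol would give the vinamidinium salt N-[3-(dimethylamino)-2-(ABC-oxy)prop-2-en-1-ylidene]-N-methylmethanaminium tetrafluoroborate F1. Base-mediated benzannulation of F1 with keto ester 17 (NaOMe, MeOH, then reflux) forms the same two ring bonds through anionic condensation and loss of dimethylamine, and returns to the route at 20.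

Step 8. What may go wrong: self-aldol condensation of aldehyde 13 before aminomethylenation, or loss of a formyl group by retro-Claisen cleavage during the alkaline hydrolysis. Fallback: set out from phenol 10. Alkylation with diethyl chloromalonate (K2CO3, acetone) would give diethyl 2-(ABC-oxy)malonate F2; LiAlH4 would reduce it to 2-(ABC-oxy)propane-1,3-diol F3; a double Swern oxidation of F3 returns to the route at 15.

Step 14. What may go wrong: slow ipso-substitution by the hindered, hydrogen-bonded phenoxide, with competing conjugate addition at the quinone C–H position, displacement of a methoxy group, or base-induced decomposition of the quinone. Fallback: set out from 20 and commercial 29. An Ullmann coupling under forcing conditions (CuI, 2,2,6,6-tetramethylheptane-3,5-dione, Cs2CO3, NMP, 120 °C) would give methyl 2-(6-formyl-2,3,4-trimethoxyphenoxy)-3-methoxy-5-(ABC-oxy)benzoate F4. Baeyer–Villiger oxidation would give methyl 2-[6-(formyloxy)-2,3,4-trimethoxyphenoxy]-3-methoxy-5-(ABC-oxy)benzoate F5, and methanolysis methyl 2-(6-hydroxy-2,3,4-trimethoxyphenoxy)-3-methoxy-5-(ABC-oxy)benzoate F6. LiAlH4 reduction of F6 returns to the route at 27 and bypasses steps 15 and 16.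

Step 15. What may go wrong: poor site selectivity of the acylation (both hydroxyls or the wrong one), and re-oxidation of the hydroquinone by air. Fallback: set out from 23, reduced to 24 as before. Saponification (LiOH, degassed THF/H2O) would give 2-(3,6-dihydroxy-2,4-dimethoxyphenoxy)-3-methoxy-5-(ABC-oxy)benzoic acid F7. Carbodiimide lactonisation at high dilution can reach only the hydroxyl ortho to the ether oxygen and would give the depsidone 7-hydroxy-4,6,8-trimethoxy-2-(ABC-oxy)-11H-dibenzo[b,e][1,4]dioxepin-11-one F8. Methylation (CH3I, K2CO3) would give 4,6,7,8-tetramethoxy-2-(ABC-oxy)-11H-dibenzo[b,e][1,4]dioxepin-11-one F9, and LiAlH4 opening of the lactone returns to the route at 27.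

Step 23. What may go wrong: sluggish coupling because of crowding by the ortho aryloxy group, reductive loss of bromine from 36, or oxidation of the electron-rich phenoxide. Fallback: set out from 36. Bromine–lithium exchange (n-BuLi, THF, −78 °C) and quenching with B(OiPr)3 would give {3,4-dimethoxy-5-[3,4,5-trimethoxy-2-(3,4,5-trimethoxyphenoxy)phenoxy]phenyl}boronic acid F10. A Chan–Lam coupling of F10 with 27 (Cu(OAc)2, pyridine, 4 Å sieves, CH2Cl2), with divalent copper and a nucleophilic aryl partner, returns to the route at 37.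

Step 26. What may go wrong: incomplete cleavage of some of the twenty methyl ethers, and oxidative degradation of the polyphenol during isolation. Fallback: set out from 40. The crude product of the BBr3 reaction would be peracetylated (Ac2O, pyridine) to the henicosaacetate of 41 F11, which is stable and can be purified on silica. Deacetylation under argon (NaOMe, MeOH, then acidic resin) returns to the route at 41.

## Further compounds

F1 | step 12 | N-[3-(dimethylamino)-2-(ABC-oxy)prop-2-en-1-ylidene]-N-methylmethanaminium tetrafluoroborate | COc1cc(OC)c(Oc2cc(OC)c(Oc3cc(OC)c(OC)c(OC)c3OC(/C=[N+](C)C)=C\N(C)C)c(OC)c2)c(OC)c1.F[B-](F)(F)F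
F2 | step 8 | diethyl 2-(ABC-oxy)malonate | COc1cc(OC)c(Oc2cc(OC)c(Oc3cc(OC)c(OC)c(OC)c3OC(C(=O)OCC)C(=O)OCC)c(OC)c2)c(OC)c1
F3 | step 8 | 2-(ABC-oxy)propane-1,3-diol | COc1cc(OC)c(Oc2cc(OC)c(Oc3cc(OC)c(OC)c(OC)c3OC(CO)CO)c(OC)c2)c(OC)c1
F4 | step 14 | methyl 2-(6-formyl-2,3,4-trimethoxyphenoxy)-3-methoxy-5-(ABC-oxy)benzoate | COc1cc(OC)c(Oc2cc(OC)c(Oc3cc(OC)c(OC)c(OC)c3Oc4cc(OC)c(Oc5c(C=O)cc(OC)c(OC)c5OC)c(C(=O)OC)c4)c(OC)c2)c(OC)c1
F5 | step 14 | methyl 2-[6-(formyloxy)-2,3,4-trimethoxyphenoxy]-3-methoxy-5-(ABC-oxy)benzoate | COc1cc(OC)c(Oc2cc(OC)c(Oc3cc(OC)c(OC)c(OC)c3Oc4cc(OC)c(Oc5c(OC=O)cc(OC)c(OC)c5OC)c(C(=O)OC)c4)c(OC)c2)c(OC)c1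
F6 | step 14 | methyl 2-(6-hydroxy-2,3,4-trimethoxyphenoxy)-3-methoxy-5-(ABC-oxy)benzoate | COc1cc(OC)c(Oc2cc(OC)c(Oc3cc(OC)c(OC)c(OC)c3Oc4cc(OC)c(Oc5c(O)cc(OC)c(OC)c5OC)c(C(=O)OC)c4)c(OC)c2)c(OC)c1
F7 | step 15 | 2-(3,6-dihydroxy-2,4-dimethoxyphenoxy)-3-methoxy-5-(ABC-oxy)benzoic acid | COc1cc(OC)c(Oc2cc(OC)c(Oc3cc(OC)c(OC)c(OC)c3Oc4cc(OC)c(Oc5c(O)cc(OC)c(O)c5OC)c(C(=O)O)c4)c(OC)c2)c(OC)c1
F8 | step 15 | 7-hydroxy-4,6,8-trimethoxy-2-(ABC-oxy)-11H-dibenzo[b,e][1,4]dioxepin-11-one | COc1cc(OC)c(Oc2cc(OC)c(Oc3cc(OC)c(OC)c(OC)c3Oc4cc(OC)c5c(c4)C(=O)Oc6cc(OC)c(O)c(OC)c6O5)c(OC)c2)c(OC)c1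
F9 | step 15 | 4,6,7,8-tetramethoxy-2-(ABC-oxy)-11H-dibenzo[b,e][1,4]dioxepin-11-one | COc1cc(OC)c(Oc2cc(OC)c(Oc3cc(OC)c(OC)c(OC)c3Oc4cc(OC)c5c(c4)C(=O)Oc6cc(OC)c(OC)c(OC)c6O5)c(OC)c2)c(OC)c1
F10 | step 23 | {3,4-dimethoxy-5-[3,4,5-trimethoxy-2-(3,4,5-trimethoxyphenoxy)phenoxy]phenyl}boronic acid | OB(O)c1cc(OC)c(OC)c(Oc2cc(OC)c(OC)c(OC)c2Oc2cc(OC)c(OC)c(OC)c2)c1
F11 | step 26 | henicosaacetate of 41 (all twenty-one hydroxyls acetylated) | CC(=O)Oc1cc(OC(C)=O)c(Oc2cc(OC(C)=O)c(Oc3cc(OC(C)=O)c(OC(C)=O)c(OC(C)=O)c3Oc3cc(OC(C)=O)c(Oc4c(Oc5cc(OC(C)=O)c(OC(C)=O)c(Oc6cc(OC(C)=O)c(OC(C)=O)c(OC(C)=O)c6Oc6cc(OC(C)=O)c(OC(C)=O)c(OC(C)=O)c6)c5)cc(OC(C)=O)c(OC(C)=O)c4OC(C)=O)c(OC(C)=O)c3)c(OC(C)=O)c2)c(OC(C)=O)c1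
A1 | alternative 1 | protected octaaryl ether with ring F as 2-fluoro-4,6-bis(aryloxy)benzaldehyde | O=Cc1c(F)cc(Oc2cc(OC)c(OC)c(OC)c2Oc2c(OC)cc(Oc3c(Oc4c(OC)cc(Oc5c(OC)cc(OC)cc5OC)cc4OC)cc(OC)c(OC)c3OC)cc2OC)cc1Oc1cc(OC)c(OC)c(OC)c1Oc1cc(OC)c(OC)c(OC)c1
A2 | alternative 1 | 2,4,6-trifluorobenzaldehyde | O=Cc1c(F)cc(F)cc1F
A3 | alternative 1 | 3,4,5-trimethoxy-2-[2,6-dimethoxy-4-(ABC-oxy)phenoxy]phenol (protected A–E pentamer phenol) | Oc1cc(OC)c(OC)c(OC)c1Oc1c(OC)cc(Oc2c(Oc3c(OC)cc(Oc4c(OC)cc(OC)cc4OC)cc3OC)cc(OC)c(OC)c2OC)cc1OC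
A4 | alternative 2 | 4-[4-(benzyloxy)-3,5-dimethoxyphenoxy]-5-[2,6-dimethoxy-4-(2,4,6-trimethoxyphenoxy)phenoxy]-2,3-dimethoxyphenol | Oc1cc(Oc2c(OC)cc(Oc3c(OC)cc(OC)cc3OC)cc2OC)c(Oc2cc(OC)c(OCc3ccccc3)c(OC)c2)c(OC)c1OC
A5 | alternative 2 | 2-(ethynyloxy)-1,3-dimethoxy-5-(2,4,6-trimethoxyphenoxy)benzene | C#COc1c(OC)cc(Oc2c(OC)cc(OC)cc2OC)cc1OC
A6 | alternative 2 | 2-[4-(benzyloxy)-3,5-dimethoxyphenoxy]-3,4-dimethoxycyclobut-2-en-1-one (racemic) | COC1C(=O)C(Oc2cc(OC)c(OCc3ccccc3)c(OC)c2)=C1OC
A7 | alternative 3 | 3,4,5-trimethoxy-2-(3,4,5-trimethoxyphenoxy)phenol (identical with 32) | Oc1cc(OC)c(OC)c(OC)c1Oc1cc(OC)c(OC)c(OC)c1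
A8 | alternative 3 | 3,4-dimethoxy-4-(1-methoxyvinyl)-2-(3,4,5-trimethoxyphenoxy)cyclobut-2-en-1-one (racemic) | C=C(OC)C1(OC)C(OC)=C(Oc2cc(OC)c(OC)c(OC)c2)C1=O
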